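Its constants belong to no real substance; the flask was simulated.

Leftover substrate was the number I went after first, and these flasks start with no catalyst, just its precatalyst.

- gamma: substrate 0.28 M; reagent 0.420 M; precatalyst 0.59 mM; time 6.0 min
- zeta: substrate 0.28 M; reagent 0.420 M; precatalyst 0.59 mM; time 10 min

    substrate + catalyst → catalyst + intermediate (k1 = 15.4 L mol⁻¹ s⁻¹)
    reagent + catalyst + intermediate → catalyst + product (k2 = 16.0 L² mol⁻² s⁻¹)
    precatalyst → catalyst (k3 = 6.57 × 10⁻⁴ s⁻¹)

* which of these there is most of at the end, counted by the substrate in it, gamma (intermediate / substrate / product)
* which of these there is most of at the end, counted by the substrate in it, zeta (intermediate / substrate / product)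
* how much there is at the end of the one of these that leads, in percent of the substrate charged: gamma
* how much there is at the end of the one of these that leads, in percent of the substrate charged: zeta

I wrote the constants as times at the charged amounts. With the whole charge as catalyst, the first step has a time of 1.83 min, shorter than the 6.0 min of gamma. But the precatalyst has a half-life of 17.6 min, longer than the 10 min of zeta, so the catalyst was still climbing through both runs and its curve sets the pace.

Let a, i and p be substrate, intermediate and product as fractions of the substrate charged. Then

a = exp(−N)

where N is the first step's constant times the area under the catalyst curve up to the reading.

That curve bends downward, so two straight lines bracket it. One keeps the starting slope and lies above the curve, which makes it the extreme with the most catalyst. The other is the chord to the end level and lies below, the extreme with the least.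

gamma, starting slope: N = 0.387, a = 67.9%
gamma, chord: N = 0.344, a = 70.9%
zeta, starting slope: N = 1.07, a = 34.1%
zeta, chord: N = 0.888, a = 41.1%

The real flask lies between each pair. Integrating the first-order rise of the catalyst gives the area itself:

gamma: N = 0.358, a = 69.9%
zeta: N = 0.946, a = 38.8%

This N, the first step's constant times the area under the catalyst curve, is my catalyst clock. I held the reagent at its charge, which makes the second step pseudo-first-order, but only as a trial, since full conversion of the substrate takes 66.7% of the reagent charge, so the hold has to be tested on the product it gives. That step then runs on the same clock at x = 0.436 of the first step's pace:

i = (exp(−xN) − exp(−N)) / (1 − x)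

gamma: i = 27.7%
zeta: i = 48.5%

The balance p = 1 − a − i then gives product that takes 1.58% of the reagent charge in gamma and 8.43% in zeta, so I let the trial stand for these two readings. So I expected substrate to lead in gamma and intermediate to lead in zeta.

The forecast gave substrate at 69.9% for gamma and intermediate at 49% for zeta, holding that “the useful clock is the time-integral of catalyst”.

The simulation gave substrate at 69.9% in gamma, with intermediate at 27.8%, and intermediate at 49.0% in zeta, with substrate at 38.8%.

The clock carries over to a neighbour of gamma charged with 2.4 × 10⁻⁴ M of precatalyst, time and other charges held. The catalyst curve is the charge times a fixed shape, so N scales with that charge and becomes 0.146. That gives a = 86.4% and i = 13.1%. The simulated neighbour held substrate at 86.4% and intermediate at 13.1% after 6.00 min.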